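**Retrosynthetic overview**

1. Ferulsinaic acid ⇐ methyl ester 23 ⇐ Mitsunobu etherification of primary alcohol 21 with umbelliferone 22; the coumarin is brought in intact and last.
2. The cis-disposed isobutenyl and propanoate arms ⇐ ozonolytic C4–C5 opening of a cis-fused hydrindan-5-one 15, then Wittig olefination; a temporary six-membered ring (ring B) relays the stereochemistry between the two arms.
3. Hydrindanone ⇐ Robinson annulation: intermolecular Michael addition of cyclopentanone 8 (as its chiral imine) to methyl vinyl ketone 9 creates the quaternary carbon (key bond), followed by aldol condensation and cis-hydrogenation.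
4. Cyclopentanone 8 ⇐ (S)-4-silyloxycyclopentenone 1 by two successive anti conjugate additions (methyl, then a hydroxymethyl equivalent with in situ enolate methylation).
5. Ring order: the cyclopentane (ring A) is present from 1 throughout; ring B is built in steps 6–7 and opened in step 10; the coumarin is attached in step 14.

Assumption: commercial (S)-4-silyloxycyclopentenone 1 (≥98% ee) is accepted as the source of absolute configuration; every other stereocentre is relayed from it.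

**Route**

Step 1
Reactants: 1 (4S)-4-[(tert-butyldimethylsilyl)oxy]cyclopent-2-en-1-one
Product: 3 (3S,4S)-4-[(tert-butyldimethylsilyl)oxy]-3-methylcyclopentan-1-one, via lithium enolate 2 (not isolated)
Conditions: Me2CuLi (MeLi, CuBr·SMe2), Et2O, −78 °C; aq. NH4Cl
Reagents that add atoms: lithium dimethylcuprate, [Li+].C[Cu-]C
Why: Conjugate addition of the Gilman cuprate occurs anti to the bulky silyloxy group, setting the methyl-bearing centre (C3 of the target ring) trans to OTBS.

Step 2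
Reactants: 3 (3S,4S)-4-[(tert-butyldimethylsilyl)oxy]-3-methylcyclopentan-1-one
Product: 4 (4S)-4-methylcyclopent-2-en-1-one
Conditions: DBU, CH2Cl2, 0 °C, 30 min (volatile product, used as a concentrated solution)
Reagents that add atoms: none
Why: E1cB β-elimination of silanolate transposes the enone so that the methyl stereocentre now flanks the β-carbon, and the short cold exposure to DBU avoids γ-deprotonation and racemisation.

Step 3
Reactants: 4 (4S)-4-methylcyclopent-2-en-1-one
Product: 6 (2S,3R,4S)-3-{[dimethyl(propan-2-yloxy)silyl]methyl}-2,4-dimethylcyclopentan-1-one, via magnesium enolate 5 (not isolated)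
Conditions: ClMgCH2SiMe2(Oi-Pr) (THF solution), CuBr·SMe2 (10 mol %), THF, −78 → −40 °C; then MeI, DMPU, −40 °C → rt
Reagents that add atoms: (isopropoxydimethylsilyl)methylmagnesium chloride, CC(C)O[Si](C)(C)C[Mg]Cl; iodomethane, CI
Why: Copper-catalysed conjugate addition of the Tamao hydroxymethyl-anion equivalent goes anti to the adjacent methyl (3,4-trans) and the regiodefined enolate is C-methylated anti to the new substituent (three-component coupling); the C2 centre is not critical because it becomes quaternary in step 6.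

Step 4
Reactants: 6 (2S,3R,4S)-3-{[dimethyl(propan-2-yloxy)silyl]methyl}-2,4-dimethylcyclopentan-1-one
Product: 7 (2S,3R,4S)-3-(hydroxymethyl)-2,4-dimethylcyclopentan-1-one
Conditions: 30% H2O2, KF, KHCO3, THF/MeOH, rt
Reagents that add atoms: hydrogen peroxide, OO
Why: Tamao oxidation converts the C–Si bond into C–OH without touching a stereocentre, under mildly basic peroxide conditions that the ketone tolerates.

Step 5
Reactants: 7 (2S,3R,4S)-3-(hydroxymethyl)-2,4-dimethylcyclopentan-1-one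
Product: 8 (2S,3R,4S)-2,4-dimethyl-3-({[tri(propan-2-yl)silyl]oxy}methyl)cyclopentan-1-one
Conditions: TIPSCl, imidazole, DMF, rt
Reagents that add atoms: chlorotri(propan-2-yl)silane, CC(C)[Si](Cl)(C(C)C)C(C)C
Why: Standard silylation of the primary alcohol; the TIPS ether survives aqueous AcOH, NaOMe, hydrogenation, ozone and the ylide, and is removed later by fluoride.

Step 6
Reactants: 8 (2S,3R,4S)-2,4-dimethyl-3-({[tri(propan-2-yl)silyl]oxy}methyl)cyclopentan-1-one; 9 but-3-en-2-one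
Product: 12 (2S,3R,4S)-2,4-dimethyl-2-(3-oxobutyl)-3-({[tri(propan-2-yl)silyl]oxy}methyl)cyclopentan-1-one, via imine 10 (not isolated), via Michael adduct imine 11 (not isolated)
Conditions: (S)-1-phenylethylamine, TsOH (cat.), PhMe, reflux (Dean–Stark); then 9, THF, 40 °C, 3 d; then 10% aq. AcOH, rt
Reagents that add atoms: water, O
Why: d'Angelo-type Michael addition, in which the imine reacts through its more substituted secondary enamine in an aza-ene-like transition state, so the new C–C bond forms regioselectively at C2 and anti to the adjacent CH2OTIPS group (the (S)-auxiliary is chosen to reinforce this face), giving the quaternary centre with the oxobutyl chain trans to CH2OTIPS.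

Step 7
Reactants: 12 (2S,3R,4S)-2,4-dimethyl-2-(3-oxobutyl)-3-({[tri(propan-2-yl)silyl]oxy}methyl)cyclopentan-1-one
Product: 14 (1R,2S,7aS)-2,7a-dimethyl-1-({[tri(propan-2-yl)silyl]oxy}methyl)-1,2,3,6,7,7a-hexahydro-5H-inden-5-one, via ketol 13 (not isolated)
Conditions: NaOMe, MeOH, 60 °C
Reagents that add atoms: none
Why: Intramolecular aldol condensation (second stage of the Robinson annulation) of the methyl ketone onto the ring carbonyl gives the six-membered enone, the only cyclisation mode that can dehydrate to a conjugated product; no stereocentre is affected.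

Step 8
Reactants: 14 (1R,2S,7aS)-2,7a-dimethyl-1-({[tri(propan-2-yl)silyl]oxy}methyl)-1,2,3,6,7,7a-hexahydro-5H-inden-5-one
Product: 15 (1R,2S,3aS,7aR)-2,7a-dimethyl-1-({[tri(propan-2-yl)silyl]oxy}methyl)octahydro-5H-inden-5-one
Conditions: H2 (1 atm), 10% Pd/C, EtOAc, rt
Reagents that add atoms: none
Why: Heterogeneous hydrogenation of 7a-methylhydrindenones adds hydrogen to C3a on the face of the angular methyl (the 2-methyl group on the opposite face helps), giving the cis-fused hydrindanone and so fixing the C3a–C4 bond cis to the C7a–C7 bond.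

Step 9
Reactants: 15 (1R,2S,3aS,7aR)-2,7a-dimethyl-1-({[tri(propan-2-yl)silyl]oxy}methyl)octahydro-5H-inden-5-one
Product: 16 trimethyl{[(1R,2S,3aS,7aR)-2,7a-dimethyl-1-({[tri(propan-2-yl)silyl]oxy}methyl)-2,3,3a,6,7,7a-hexahydro-1H-inden-5-yl]oxy}silane
Conditions: TMSCl, Et3N, DMF, 90 °C
Reagents that add atoms: chlorotrimethylsilane, C[Si](C)(C)Cl
Why: Under equilibrating (House) silyl enol ether conditions a cis-fused six-ring ketone of this type enolises towards the ring-fusion carbon (the 5β-3-keto-steroid pattern), so the C4=C5 enol ether is expected; no stereocentre changes.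

Step 10
Reactants: 16 trimethyl{[(1R,2S,3aS,7aR)-2,7a-dimethyl-1-({[tri(propan-2-yl)silyl]oxy}methyl)-2,3,3a,6,7,7a-hexahydro-1H-inden-5-yl]oxy}silane
Product: 18 3-[(1S,2R,3S,5R)-5-formyl-1,3-dimethyl-2-({[tri(propan-2-yl)silyl]oxy}methyl)cyclopentyl]propanoic acid, via trimethylsilyl ester 17 (not isolated)
Conditions: O3, CH2Cl2, −78 °C; then Me2S, −78 °C → rt; H2O
Reagents that add atoms: ozone, O=[O+][O-]
Why: Ozonolysis of the silyl enol ether cleaves C4–C5 so that C4 becomes the aldehyde and C5 the carboxylic acid, and the cold neutral work-up leaves the α-stereocentre of the aldehyde untouched.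

Step 11
Reactants: 18 3-[(1S,2R,3S,5R)-5-formyl-1,3-dimethyl-2-({[tri(propan-2-yl)silyl]oxy}methyl)cyclopentyl]propanoic acid
Product: 19 methyl 3-[(1S,2R,3S,5R)-5-formyl-1,3-dimethyl-2-({[tri(propan-2-yl)silyl]oxy}methyl)cyclopentyl]propanoate
Conditions: CH2N2, Et2O, 0 °C (titrated to faint yellow)
Reagents that add atoms: diazomethane, C=[N+]=[N-]
Why: Esterification with diazomethane is instantaneous and neutral, so the epimerisable aldehyde is not exposed to base.

Step 12
Reactants: 19 methyl 3-[(1S,2R,3S,5R)-5-formyl-1,3-dimethyl-2-({[tri(propan-2-yl)silyl]oxy}methyl)cyclopentyl]propanoate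
Product: 20 methyl 3-[(1R,2R,3S,5S)-1,3-dimethyl-5-(2-methylprop-1-en-1-yl)-2-({[tri(propan-2-yl)silyl]oxy}methyl)cyclopentyl]propanoate
Conditions: [i-PrPPh3]I, n-BuLi, THF, 0 °C; then 19, −78 → 0 °C
Reagents that add atoms: isopropyltriphenylphosphonium iodide, CC(C)[P+](c1ccccc1)(c1ccccc1)c1ccccc1.[I-]
Why: Wittig olefination with the non-stabilised isopropylidene ylide at low temperature is faster than α-deprotonation of the hindered aldehyde, so the ring configuration is retained while the 2-methylprop-1-enyl group is formed; the methyl ester does not react.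

Step 13
Reactants: 20 methyl 3-[(1R,2R,3S,5S)-1,3-dimethyl-5-(2-methylprop-1-en-1-yl)-2-({[tri(propan-2-yl)silyl]oxy}methyl)cyclopentyl]propanoate
Product: 21 methyl 3-[(1R,2R,3S,5S)-2-(hydroxymethyl)-1,3-dimethyl-5-(2-methylprop-1-en-1-yl)cyclopentyl]propanoate
Conditions: TBAF, AcOH, THF, rt → 40 °C
Reagents that add atoms: none
Why: Fluoride-mediated desilylation, buffered with AcOH so that the methyl ester is neither hydrolysed nor attacked by the liberated alkoxide.

Step 14
Reactants: 21 methyl 3-[(1R,2R,3S,5S)-2-(hydroxymethyl)-1,3-dimethyl-5-(2-methylprop-1-en-1-yl)cyclopentyl]propanoate; 22 7-hydroxy-2H-chromen-2-one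
Product: 23 methyl 3-[(1R,2R,3S,5S)-1,3-dimethyl-5-(2-methylprop-1-en-1-yl)-2-{[(2-oxo-2H-chromen-7-yl)oxy]methyl}cyclopentyl]propanoate
Conditions: PPh3, DIAD, THF, 0 °C → rt
Reagents that add atoms: none
Why: Mitsunobu etherification, in which the acidic phenol displaces the activated primary hydroxyl at a CH2 carbon, so no stereocentre is involved.

Step 15
Reactants: 23 methyl 3-[(1R,2R,3S,5S)-1,3-dimethyl-5-(2-methylprop-1-en-1-yl)-2-{[(2-oxo-2H-chromen-7-yl)oxy]methyl}cyclopentyl]propanoate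
Product: 25 ferulsinaic acid (3-[(1R,2R,3S,5S)-1,3-dimethyl-5-(2-methylprop-1-en-1-yl)-2-{[(2-oxo-2H-chromen-7-yl)oxy]methyl}cyclopentyl]propanoic acid), via lithium carboxylate 24 (not isolated)
Conditions: LiOH, THF/H2O, rt; then 1 M HCl to pH 2
Reagents that add atoms: lithium hydroxide, [Li+].[OH-]
Why: Saponification of the methyl ester, and acidification protonates the carboxylate and recloses any coumarin lactone that opened in base.

**Compound list**

1 | (4S)-4-[(tert-butyldimethylsilyl)oxy]cyclopent-2-en-1-one | O=C1C=C[C@@H](O[Si](C)(C)C(C)(C)C)C1 | starting material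
2 | lithium (3S,4S)-4-[(tert-butyldimethylsilyl)oxy]-3-methylcyclopent-1-en-1-olate | [Li]OC1=C[C@H](C)[C@@H](O[Si](C)(C)C(C)(C)C)C1 | intermediate
3 | (3S,4S)-4-[(tert-butyldimethylsilyl)oxy]-3-methylcyclopentan-1-one | O=C1C[C@H](C)[C@@H](O[Si](C)(C)C(C)(C)C)C1 | intermediate
4 | (4S)-4-methylcyclopent-2-en-1-one | O=C1C[C@H](C)C=C1 | intermediate
5 | chloromagnesium (3R,4S)-3-{[dimethyl(propan-2-yloxy)silyl]methyl}-4-methylcyclopent-1-en-1-olate | Cl[Mg]OC=1C[C@H](C)[C@@H](C[Si](C)(C)OC(C)C)C=1 | intermediate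
6 | (2S,3R,4S)-3-{[dimethyl(propan-2-yloxy)silyl]methyl}-2,4-dimethylcyclopentan-1-one | O=C1C[C@H](C)[C@@H](C[Si](C)(C)OC(C)C)[C@@H]1C | intermediate
7 | (2S,3R,4S)-3-(hydroxymethyl)-2,4-dimethylcyclopentan-1-one | O=C1C[C@H](C)[C@@H](CO)[C@@H]1C | intermediate
8 | (2S,3R,4S)-2,4-dimethyl-3-({[tri(propan-2-yl)silyl]oxy}methyl)cyclopentan-1-one | O=C1C[C@H](C)[C@@H](CO[Si](C(C)C)(C(C)C)C(C)C)[C@@H]1C | intermediate
9 | but-3-en-2-one (methyl vinyl ketone) | CC(=O)C=C | starting material
10 | (1S)-N-[(2S,3R,4S)-2,4-dimethyl-3-({[tri(propan-2-yl)silyl]oxy}methyl)cyclopentylidene]-1-phenylethan-1-amine (C=N geometry not fixed; C2 equilibrates through the enamine) | C[C@H](N=C1C[C@H](C)[C@@H](CO[Si](C(C)C)(C(C)C)C(C)C)[C@@H]1C)c1ccccc1 | intermediate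
11 | 4-[(1S,2R,3S)-1,3-dimethyl-5-{[(1S)-1-phenylethyl]imino}-2-({[tri(propan-2-yl)silyl]oxy}methyl)cyclopentyl]butan-2-one | C[C@H](N=C1C[C@H](C)[C@@H](CO[Si](C(C)C)(C(C)C)C(C)C)[C@]1(C)CCC(C)=O)c1ccccc1 | intermediate
12 | (2S,3R,4S)-2,4-dimethyl-2-(3-oxobutyl)-3-({[tri(propan-2-yl)silyl]oxy}methyl)cyclopentan-1-one | O=C1C[C@H](C)[C@@H](CO[Si](C(C)C)(C(C)C)C(C)C)[C@]1(C)CCC(C)=O | intermediate
13 | (1R,2S,3aR,7aS)-3a-hydroxy-2,7a-dimethyl-1-({[tri(propan-2-yl)silyl]oxy}methyl)octahydro-5H-inden-5-one (cis-fused ketol) | O=C1C[C@]2(O)C[C@H](C)[C@@H](CO[Si](C(C)C)(C(C)C)C(C)C)[C@]2(C)CC1 | intermediate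
14 | (1R,2S,7aS)-2,7a-dimethyl-1-({[tri(propan-2-yl)silyl]oxy}methyl)-1,2,3,6,7,7a-hexahydro-5H-inden-5-one | O=C1C=C2C[C@H](C)[C@@H](CO[Si](C(C)C)(C(C)C)C(C)C)[C@]2(C)CC1 | intermediate
15 | (1R,2S,3aS,7aR)-2,7a-dimethyl-1-({[tri(propan-2-yl)silyl]oxy}methyl)octahydro-5H-inden-5-one (cis ring fusion) | O=C1C[C@@H]2C[C@H](C)[C@@H](CO[Si](C(C)C)(C(C)C)C(C)C)[C@]2(C)CC1 | intermediate
16 | trimethyl{[(1R,2S,3aS,7aR)-2,7a-dimethyl-1-({[tri(propan-2-yl)silyl]oxy}methyl)-2,3,3a,6,7,7a-hexahydro-1H-inden-5-yl]oxy}silane | C[Si](C)(C)OC1=C[C@@H]2C[C@H](C)[C@@H](CO[Si](C(C)C)(C(C)C)C(C)C)[C@]2(C)CC1 | intermediate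
17 | trimethylsilyl 3-[(1S,2R,3S,5R)-5-formyl-1,3-dimethyl-2-({[tri(propan-2-yl)silyl]oxy}methyl)cyclopentyl]propanoate | O=C[C@@H]1C[C@H](C)[C@@H](CO[Si](C(C)C)(C(C)C)C(C)C)[C@]1(C)CCC(=O)O[Si](C)(C)C | intermediate
18 | 3-[(1S,2R,3S,5R)-5-formyl-1,3-dimethyl-2-({[tri(propan-2-yl)silyl]oxy}methyl)cyclopentyl]propanoic acid | O=C[C@@H]1C[C@H](C)[C@@H](CO[Si](C(C)C)(C(C)C)C(C)C)[C@]1(C)CCC(=O)O | intermediate
19 | methyl 3-[(1S,2R,3S,5R)-5-formyl-1,3-dimethyl-2-({[tri(propan-2-yl)silyl]oxy}methyl)cyclopentyl]propanoate | O=C[C@@H]1C[C@H](C)[C@@H](CO[Si](C(C)C)(C(C)C)C(C)C)[C@]1(C)CCC(=O)OC | intermediate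
20 | methyl 3-[(1R,2R,3S,5S)-1,3-dimethyl-5-(2-methylprop-1-en-1-yl)-2-({[tri(propan-2-yl)silyl]oxy}methyl)cyclopentyl]propanoate | CC(C)=C[C@@H]1C[C@H](C)[C@@H](CO[Si](C(C)C)(C(C)C)C(C)C)[C@]1(C)CCC(=O)OC | intermediate
21 | methyl 3-[(1R,2R,3S,5S)-2-(hydroxymethyl)-1,3-dimethyl-5-(2-methylprop-1-en-1-yl)cyclopentyl]propanoate | CC(C)=C[C@@H]1C[C@H](C)[C@@H](CO)[C@]1(C)CCC(=O)OC | intermediate
22 | 7-hydroxy-2H-chromen-2-one (umbelliferone) | Oc1ccc2ccc(=O)oc2c1 | starting material
23 | methyl 3-[(1R,2R,3S,5S)-1,3-dimethyl-5-(2-methylprop-1-en-1-yl)-2-{[(2-oxo-2H-chromen-7-yl)oxy]methyl}cyclopentyl]propanoate | CC(C)=C[C@@H]1C[C@H](C)[C@@H](COc2ccc3ccc(=O)oc3c2)[C@]1(C)CCC(=O)OC | intermediate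
24 | lithium 3-[(1R,2R,3S,5S)-1,3-dimethyl-5-(2-methylprop-1-en-1-yl)-2-{[(2-oxo-2H-chromen-7-yl)oxy]methyl}cyclopentyl]propanoate | CC(C)=C[C@@H]1C[C@H](C)[C@@H](COc2ccc3ccc(=O)oc3c2)[C@]1(C)CCC(=O)[O-].[Li+] | intermediate
25 | ferulsinaic acid, 3-[(1R,2R,3S,5S)-1,3-dimethyl-5-(2-methylprop-1-en-1-yl)-2-{[(2-oxo-2H-chromen-7-yl)oxy]methyl}cyclopentyl]propanoic acid | CC(C)=C[C@@H]1C[C@H](C)[C@@H](COc2ccc3ccc(=O)oc3c2)[C@]1(C)CCC(=O)O | target

**Step count and weak points**

Total step count: 15. Longest linear sequence: 15 steps (1 → 25); the route is fully linear, with 9 and 22 entering as purchased fragments.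

The three steps most likely to fail:

Step 6 (Michael addition that builds the quaternary carbon next to a substituted ring carbon; imine formation and addition may be slow). The fallback sets out from 8 and comes back to the route at 12. Ketone 8 is converted with TMSCl, Et3N, DMF at 90 °C into the more substituted silyl enol ether trimethyl{[(3R,4S)-2,4-dimethyl-3-({[tri(propan-2-yl)silyl]oxy}methyl)cyclopent-1-en-1-yl]oxy}silane F1. F1 then undergoes a Mukaiyama–Michael addition to 9 (TiCl4, CH2Cl2, −78 °C; aqueous work-up), again anti to the CH2OTIPS group, to give 12 without any auxiliary.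

Step 9 (regiochemistry of enolisation, C4 against C6). The fallback sets out from 14 and comes back to the route at 18. Enone 14 is subjected to 1,4-hydrosilylation (Et3SiH, RhCl(PPh3)3 cat., PhH, 60 °C), which by mechanism can only give the C4=C5 silyl enol ether triethyl{[(1R,2S,3aS,7aR)-2,7a-dimethyl-1-({[tri(propan-2-yl)silyl]oxy}methyl)-2,3,3a,6,7,7a-hexahydro-1H-inden-5-yl]oxy}silane F2. Hydrogen is expected to go to C3a on the face of the angular methyl, as in step 8, but this must be confirmed. Ozonolysis of F2 as in step 10 gives 18.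

Step 12 (Wittig reaction on a hindered, epimerisable aldehyde). The fallback sets out from 19 and comes back to the route at 20. Aldehyde 19 is methylenated under non-basic Lombardo conditions (Zn, CH2Br2, TiCl4, THF, 0 °C) to methyl 3-[(1R,2R,3S,5S)-5-ethenyl-1,3-dimethyl-2-({[tri(propan-2-yl)silyl]oxy}methyl)cyclopentyl]propanoate F3. Cross-metathesis of F3 with 2-methylbut-2-ene (used as solvent; second-generation Grubbs catalyst, RuCl2(=CHPh)(PCy3)(1,3-dimesitylimidazolidin-2-ylidene), 40 °C) then gives 20.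

**Further compounds**

F1 | step 6 | trimethyl{[(3R,4S)-2,4-dimethyl-3-({[tri(propan-2-yl)silyl]oxy}methyl)cyclopent-1-en-1-yl]oxy}silane | C[Si](C)(C)OC=1C[C@H](C)[C@@H](CO[Si](C(C)C)(C(C)C)C(C)C)C=1C
F2 | step 9 | triethyl{[(1R,2S,3aS,7aR)-2,7a-dimethyl-1-({[tri(propan-2-yl)silyl]oxy}methyl)-2,3,3a,6,7,7a-hexahydro-1H-inden-5-yl]oxy}silane | CC[Si](CC)(CC)OC1=C[C@@H]2C[C@H](C)[C@@H](CO[Si](C(C)C)(C(C)C)C(C)C)[C@]2(C)CC1
F3 | step 12 | methyl 3-[(1R,2R,3S,5S)-5-ethenyl-1,3-dimethyl-2-({[tri(propan-2-yl)silyl]oxy}methyl)cyclopentyl]propanoate | C=C[C@@H]1C[C@H](C)[C@@H](CO[Si](C(C)C)(C(C)C)C(C)C)[C@]1(C)CCC(=O)OC
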